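Compound numbers are fixed by the steps below and used throughout.

## Analysis of the target

The target 23 is an open-chain diarylalkene: two 1,3,5-trisubstituted benzene rings joined by an unbranched fourteen-carbon chain. Counted from ring A, C1 to C7 are methylenes, C8=C9 is an E double bond, and C10 to C14 are methylenes ending at ring B. There is no stereocentre; the only stereochemical element is the geometry of the C8=C9 olefin, which is isolated from both rings and must therefore be set cleanly when it is made. Ring B is a 5-alkylresorcinol with two equivalent hydroxyls; ring A carries one hydroxyl (C1'), one methoxyl (C3') and the chain (C5'), all meta to one another. The free phenols are electron-rich and oxidise easily in basic, aerated media, and the olefin rules out hydrogenolytic deprotection and any reagent that could add to it or move it. The real difficulty is oxygen differentiation: of three similar phenolic oxygens exactly one is methylated, and the two oxygens of ring A are equivalent in any resorcinol precursor, so late methylation would be statistical. The strategy rests on the 1,3,5-pattern of ring A: C1' with its hydroxyl, C6', C5' with the chain and C4' map onto a 3-alkylcyclobutenone, and C2' and C3' with the methoxyl map onto methoxyethyne, so the two oxygens are different from the moment the ring exists.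

## Retrosynthetic reasoning

**23 to 22.** The last disconnection is the two O–Si bonds on ring B. Ring B is carried as its bis(triisopropylsilyl) ether 22 because these ethers tolerate organomagnesium reagents, dilute acid and heat, and can be cleaved at silicon under buffered conditions that touch neither the methyl ether, the ring A phenol nor the olefin. Ring A needs no protection or methylation at any point.

**22 to 14 and 17.** Ring A of 22 is cut at C1'–C2' and C3'–C4'. This releases C2' and C3' with the methoxyl as methoxyethyne 17, and leaves C1', C6', C5' and C4' as the four-membered enone 14. The cut is made here because it is the only one that delivers hydroxyl and methoxyl from different reagents. The forward reaction must open 14 to vinylketene 18, add 17 across the ketene C=C bond with the right orientation to give cyclobutenone 19, reopen to dienylketene 20, close to cyclohexadienone 21 and tautomerise.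

**17 to 15.** The alkyne is traced to chloroacetal 15 by two base-induced β-eliminations, passing through alkynide 16. It is made fresh because it is volatile and does not keep.

**14 to 10 and 11.** The bond between cyclobutenone C3 and chain C1 is cut. The chain becomes the nucleophile (Grignard reagent 12 from bromide 10) and the ring the electrophile, the vinylogous ester 11. Addition to the carbonyl gives 13, and acid transposes the carbonyl, so the alkyl group ends up on the β-carbon of the enone as required.

**10 to 9.** The C–Br bond is traced to the primary alcohol of 9, a neutral exchange that leaves the silyl ethers and the olefin alone.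

**9 to 5 and 7.** The bond between ring B and chain C14 is cut, giving aryl bromide 7 and the terminal alkene of dienol 5. Hydroboration of 5 gives borane 8, which is coupled under palladium catalysis. The cut is placed here so that ring B joins after the dissolving-metal step and its silyl ethers are not exposed to those conditions in the main line. The borane reagent also distinguishes the terminal from the internal double bond.

**7 to 6.** The silyl ethers are traced to the two phenols of bromoresorcinol 6.

**5 to 4.** The E olefin is traced to the alkyne of 4. Dissolving-metal reduction gives the trans-alkene with high geometric fidelity and leaves an isolated terminal alkene alone. This is why the chain carries an alkyne at C8–C9.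

**4 to 1 and 2.** The C9–C10 bond is cut next to the alkyne. The dianion 3 of alkynol 1 is alkylated at carbon by bromide 2, which joins two simple purchased pieces without a protecting group.

## Alternatives that were turned down

Alternative 1: The chain is cut on both sides of the future olefin, at C7–C8 and C9–C10. This leaves ethyne A4 as a two-carbon linchpin between a ring A heptyl bromide, 1-(7-bromoheptyl)-3-methoxy-5-(methoxymethoxy)benzene A2, and a ring B pentyl bromide, 1-(5-bromopentyl)-3,5-bis(methoxymethoxy)benzene A3. In the forward direction monometalated A4 would be alkylated with A2, metalated again in the same flask and alkylated with A3 to give the diarylalkyne A1. Dissolving-metal reduction and acid removal of the acetal groups would finish.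
- For: it is highly convergent, both chain bonds form in one pot, and the olefin geometry comes from the same alkyne reduction used here. On convergence and on the simplicity of the bond-forming event it is at least as good as the chosen plan.
- Against: A2 already contains the differentiated ring A, so the central problem moves into a building block. That block needs either a statistical monomethylation of a symmetrical resorcinol or a purchased differentiated arene, followed by chain attachment, and A3 needs its own sequence.
- Against: sequential one-pot alkylation of A4 tends to give symmetrical dialkylation through proton exchange between mono- and dimetalated species. Those by-products would be greasy close relatives of A1 and hard to remove.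
- Against: the reagent that installs methoxymethyl ethers is a regulated carcinogen.
- Comparison: the chosen plan gives up some convergence, but ring A's oxygen pattern is created by the ring-forming reaction itself, so no differentiation step is needed.

Alternative 2: Ring A is opened between the chain-bearing carbon and its ortho carbon and traced to a linear tricarbonyl chain, the diketo-dioxinone A6, whose 2,2-dimethyl-1,3-dioxin-4-one ring masks a β-keto acid. A tertiary amine and then mild acid would trigger aldol attack of dioxinone C5 on the chain-terminal ketone and dehydration, giving benzodioxinone A5.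
- For: the conditions are mild and biomimetic, and the substitution pattern is fixed by the chain. The two ring oxygens emerge differentiated, one free and one locked in the dioxinone ring, so the free one can be methylated selectively. On this central point it equals the chosen strategy.
- Against: A5 carries a carboxyl carbon that the target lacks. After methylation the dioxinone ring must be hydrolysed and the freed carboxyl group removed by decarboxylation, three operations before final deprotection.
- Against: A6 is a sensitive tricarbonyl compound that must be built by successive Claisen-type acylations from a long-chain acyl donor already carrying the olefin and ring B.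
- Comparison: the chosen benzannulation forms ring A with exactly the atoms required and leaves one step after it; this plan is clearly longer.

Alternative 3: Here ring B is disconnected. It is taken back to the cyclohexane-1,3-dione A7, which would arise from methyl enone A8 and dimethyl propanedioate A9 by Michael addition of A9 to A8, Claisen closure, ester hydrolysis and decarboxylation in one pot under alkoxide base.
- For: this is textbook ring synthesis, it forms two C–C bonds, and ring B's oxygens need no protecting groups while they are carbonyls.
- Against: A7 must then be dehydrogenated to the resorcinol next to an isolated E olefin and an electron-rich free phenol. Halogenation and dehydrohalogenation, high-temperature metal-catalysed dehydrogenation, and quinone oxidants all threaten the double bond (addition or migration) and ring A (oxidation).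
- Against: A8 already carries the 3-hydroxy-5-methoxyphenyl group, so ring A's differentiation is left unsolved, and the enone needs an extra olefination.
- Comparison: this plan constructs the easy ring and has to acquire the hard one; the chosen plan constructs the hard one and buys the easy one.

Key step: step 8

Remark: 3-ethoxycyclobut-2-en-1-one 11 is taken as a purchasable building block; methoxyethyne 17 is too volatile and unstable to stock and is made fresh in step 7.

## Route

Step 1
Reactants: 1 non-8-yn-1-ol; 2 5-bromopent-1-ene
Product: 4 tetradec-13-en-8-yn-1-ol, via dilithio non-8-yn-1-ol 3 (not isolated)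
Conditions: n-BuLi (2.1 equiv), THF/DMPU, −78 °C; then 2, −78 °C to rt; H2O
Reagents that add atoms: none
Why: Two equivalents of base give the alkoxide–acetylide dianion 3, whose carbon end is the far better nucleophile in the presence of DMPU, so the primary bromide is taken by SN2 alkylation at carbon (acetylide alkylation); the bromide has no activated β-hydrogen, so elimination should be minor.

Step 2
Reactants: 4 tetradec-13-en-8-yn-1-ol
Product: 5 (E)-tetradeca-8,13-dien-1-ol
Conditions: Na, liq. NH3/THF, −33 °C; then NH4Cl
Reagents that add atoms: none
Why: Dissolving-metal reduction of the internal alkyne runs through the radical anion and the more stable trans vinyl anion, which sets the E geometry of C8=C9; the isolated terminal alkene is not reduced when no alcohol is added and the excess of sodium is kept small.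

Step 3
Reactants: 6 5-bromobenzene-1,3-diol
Product: 7 1-bromo-3,5-bis(triisopropylsilyloxy)benzene
Conditions: TIPSCl, imidazole, DMF, rt
Reagents that add atoms: triisopropylsilyl chloride, CC(C)[Si](Cl)(C(C)C)C(C)C
Why: Imidazole-promoted silylation of both phenols; the bulky triisopropylsilyl aryl ethers should survive the aqueous base of step 4, the Grignard reagent and the dilute acid of step 6.

Step 4
Reactants: 5 (E)-tetradeca-8,13-dien-1-ol; 7 1-bromo-3,5-bis(triisopropylsilyloxy)benzene
Product: 9 (E)-14-[3,5-bis(triisopropylsilyloxy)phenyl]tetradec-8-en-1-ol, via alkylborane 8 (not isolated)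
Conditions: 9-BBN (2.2 equiv), THF, 0 °C to rt; then 7, Pd(dppf)Cl2 (5 mol%), 3 M aq K3PO4, DMF, 60 °C
Reagents that add atoms: none
Why: 9-BBN hydroborates the monosubstituted alkene at its terminus and leaves the E-disubstituted one, one equivalent being taken up by the hydroxyl as a borinate that the aqueous base hydrolyses; B-alkyl Suzuki–Miyaura coupling then joins the primary alkylborane to 7, the bidentate ligand dppf (1,1'-bis(diphenylphosphino)ferrocene) favouring reductive elimination over β-hydride elimination.

Step 5
Reactants: 9 (E)-14-[3,5-bis(triisopropylsilyloxy)phenyl]tetradec-8-en-1-ol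
Product: 10 1-[(E)-14-bromotetradec-6-enyl]-3,5-bis(triisopropylsilyloxy)benzene
Conditions: CBr4, PPh3, CH2Cl2, 0 °C
Reagents that add atoms: carbon tetrabromide, BrC(Br)(Br)Br
Why: Appel reaction: bromide displaces the alkoxyphosphonium group by SN2 under neutral conditions that touch neither the silyl ethers nor the olefin.

Step 6
Reactants: 10 1-[(E)-14-bromotetradec-6-enyl]-3,5-bis(triisopropylsilyloxy)benzene; 11 3-ethoxycyclobut-2-en-1-one
Product: 14 3-[(E)-14-[3,5-bis(triisopropylsilyloxy)phenyl]tetradec-8-enyl]cyclobut-2-en-1-one, via Grignard reagent 12 (not isolated), via magnesium alkoxide 13 (not isolated)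
Conditions: Mg, THF, rt to 40 °C; then 11, THF, −78 to 0 °C; then 1 M aq HCl, 0 °C to rt
Reagents that add atoms: water, O
Why: Magnesium insertion gives 12, which adds 1,2 to the carbonyl of the vinylogous ester 11; dilute acid ionises the tertiary allylic alkoxide 13 to an ethoxy-stabilised allyl cation that is hydrolysed with loss of ethanol, so the carbonyl reappears at the former ethoxy carbon (Stork–Danheiser-type alkylative carbonyl transposition). Aryl silyl ethers and the olefin should tolerate brief exposure to 1 M acid.

Step 7
Reactants: 15 2-chloro-1,1-dimethoxyethane
Product: 17 methoxyethyne, via sodium methoxyethynide 16 (not isolated)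
Conditions: NaNH2 (3 equiv), liq. NH3, −33 °C; then cold aq NaCl, distil into toluene at −78 °C
Reagents that add atoms: none
Why: Three equivalents of NaNH2 remove methanol and then hydrogen chloride from the chloroacetal and hold the product as alkynide 16 (double β-elimination, the standard preparation of 1-alkoxyalkynes); cold aqueous quench protonates it, and the alkyne (b.p. about 23 °C) is distilled into cold toluene and used at once.

Step 8
Reactants: 14 3-[(E)-14-[3,5-bis(triisopropylsilyloxy)phenyl]tetradec-8-enyl]cyclobut-2-en-1-one; 17 methoxyethyne
Product: 22 3-[(E)-14-[3,5-bis(triisopropylsilyloxy)phenyl]tetradec-8-enyl]-5-methoxyphenol, via vinylketene 18 (not isolated), via 4-alkenylcyclobutenone 19 (not isolated), via dienylketene 20 (not isolated), via cyclohexadienone 21 (not isolated)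
Conditions: 17 (4 equiv), toluene, sealed tube, 80 °C
Reagents that add atoms: none
Why: Danheiser benzannulation, the known thermal union of cyclobutenones with 1-alkoxyalkynes. At 80 °C cyclobutenone 14 undergoes reversible four-electron conrotatory opening of its C1–C4 bond to vinylketene 18. The electron-rich alkyne 17 adds across the ketene C=C bond in a [2+2] cycloaddition in which its unsubstituted, nucleophilic carbon bonds to the ketene carbonyl carbon and its methoxy-bearing carbon to the former C2, the same polarity by which ketenes and 1-alkoxyalkynes give 3-alkoxycyclobutenones, so 19 already has the methoxyl where it will sit meta to the hydroxyl. A second four-electron opening of 19 gives dienylketene 20, and the isomer with the ketene and the alkenyl group cis on the central double bond is drained by a thermal disrotatory six-electron electrocyclization that joins the ketene carbon to the terminal methylene and closes ring A as cyclohexadienone 21. Tautomerization of 21 to the phenol is irreversible and pulls the cascade forward. No stereocentre appears in the product, since the one in 19 is lost on ring opening. The step needs regioselectivity (secured by the polarization of the ynol ether), chemoselectivity for the alkyne over the isolated E olefin (an unactivated trans-dialkylethene is a very poor ketenophile and 17 is in excess) and survival of the silyl ethers (the medium is neutral and aprotic). The excess of alkyne should also keep the product phenol from being acylated by 18.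

Step 9
Reactants: 22 3-[(E)-14-[3,5-bis(triisopropylsilyloxy)phenyl]tetradec-8-enyl]-5-methoxyphenol
Product: 23 5-[(E)-14-(3-hydroxy-5-methoxyphenyl)tetradec-6-enyl]benzene-1,3-diol
Conditions: TBAF, AcOH, THF, 0 °C to rt
Reagents that add atoms: none
Why: Fluoride attacks silicon and releases both ring B phenols (silyl ether cleavage); acetic acid buffers the medium so that the electron-rich triphenol is not exposed to base and air, and the methyl ether and the olefin are inert.

## Compound list

1 | non-8-yn-1-ol | C#CCCCCCCCO | starting material
2 | 5-bromopent-1-ene | C=CCCCBr | starting material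
3 | dilithium salt of non-8-yn-1-ol (lithium alkoxide and lithium acetylide) | [Li]C#CCCCCCCCO[Li] | intermediate
4 | tetradec-13-en-8-yn-1-ol | OCCCCCCCC#CCCCC=C | intermediate
5 | (E)-tetradeca-8,13-dien-1-ol | OCCCCCCC/C=C/CCCC=C | intermediate
6 | 5-bromobenzene-1,3-diol | Oc1cc(O)cc(Br)c1 | starting material
7 | 1-bromo-3,5-bis(triisopropylsilyloxy)benzene | Brc1cc(O[Si](C(C)C)(C(C)C)C(C)C)cc(O[Si](C(C)C)(C(C)C)C(C)C)c1 | intermediate
8 | 9-[(E)-14-(9-borabicyclo[3.3.1]nonan-9-yloxy)tetradec-6-enyl]-9-borabicyclo[3.3.1]nonane | B1(CCCCC/C=C/CCCCCCCOB2C3CCCC2CCC3)C2CCCC1CCC2 | intermediate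
9 | (E)-14-[3,5-bis(triisopropylsilyloxy)phenyl]tetradec-8-en-1-ol | OCCCCCCC/C=C/CCCCCc1cc(O[Si](C(C)C)(C(C)C)C(C)C)cc(O[Si](C(C)C)(C(C)C)C(C)C)c1 | intermediate
10 | 1-[(E)-14-bromotetradec-6-enyl]-3,5-bis(triisopropylsilyloxy)benzene | BrCCCCCCC/C=C/CCCCCc1cc(O[Si](C(C)C)(C(C)C)C(C)C)cc(O[Si](C(C)C)(C(C)C)C(C)C)c1 | intermediate
11 | 3-ethoxycyclobut-2-en-1-one | CCOC1=CC(=O)C1 | starting material
12 | [(E)-14-[3,5-bis(triisopropylsilyloxy)phenyl]tetradec-8-enyl]magnesium bromide | Br[Mg]CCCCCCC/C=C/CCCCCc1cc(O[Si](C(C)C)(C(C)C)C(C)C)cc(O[Si](C(C)C)(C(C)C)C(C)C)c1 | intermediate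
13 | bromomagnesium 1-[(E)-14-[3,5-bis(triisopropylsilyloxy)phenyl]tetradec-8-enyl]-3-ethoxycyclobut-2-en-1-olate (racemic) | CCOC1=CC(CCCCCCC/C=C/CCCCCc2cc(O[Si](C(C)C)(C(C)C)C(C)C)cc(O[Si](C(C)C)(C(C)C)C(C)C)c2)(O[Mg]Br)C1 | intermediate
14 | 3-[(E)-14-[3,5-bis(triisopropylsilyloxy)phenyl]tetradec-8-enyl]cyclobut-2-en-1-one | O=C1CC(CCCCCCC/C=C/CCCCCc2cc(O[Si](C(C)C)(C(C)C)C(C)C)cc(O[Si](C(C)C)(C(C)C)C(C)C)c2)=C1 | intermediate
15 | 2-chloro-1,1-dimethoxyethane | COC(CCl)OC | starting material
16 | sodium methoxyethynide | COC#C[Na] | intermediate
17 | methoxyethyne | COC#C | intermediate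
18 | 3-[(E)-14-[3,5-bis(triisopropylsilyloxy)phenyl]tetradec-8-enyl]buta-1,3-dien-1-one (vinylketene) | O=C=CC(=C)CCCCCCC/C=C/CCCCCc1cc(O[Si](C(C)C)(C(C)C)C(C)C)cc(O[Si](C(C)C)(C(C)C)C(C)C)c1 | intermediate
19 | 4-[(E)-16-[3,5-bis(triisopropylsilyloxy)phenyl]hexadeca-1,10-dien-2-yl]-3-methoxycyclobut-2-en-1-one (racemic at C4) | COC1=CC(=O)C1C(=C)CCCCCCC/C=C/CCCCCc1cc(O[Si](C(C)C)(C(C)C)C(C)C)cc(O[Si](C(C)C)(C(C)C)C(C)C)c1 | intermediate
20 | (3E)-5-[(E)-14-[3,5-bis(triisopropylsilyloxy)phenyl]tetradec-8-enyl]-3-methoxyhexa-1,3,5-trien-1-one (dienylketene, ketene and alkenyl group cis on the central double bond) | O=C=C/C(OC)=C\C(=C)CCCCCCC/C=C/CCCCCc1cc(O[Si](C(C)C)(C(C)C)C(C)C)cc(O[Si](C(C)C)(C(C)C)C(C)C)c1 | intermediate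
21 | 5-[(E)-14-[3,5-bis(triisopropylsilyloxy)phenyl]tetradec-8-enyl]-3-methoxycyclohexa-2,4-dien-1-one | COC1=CC(=O)CC(CCCCCCC/C=C/CCCCCc2cc(O[Si](C(C)C)(C(C)C)C(C)C)cc(O[Si](C(C)C)(C(C)C)C(C)C)c2)=C1 | intermediate
22 | 3-[(E)-14-[3,5-bis(triisopropylsilyloxy)phenyl]tetradec-8-enyl]-5-methoxyphenol | COc1cc(O)cc(CCCCCCC/C=C/CCCCCc2cc(O[Si](C(C)C)(C(C)C)C(C)C)cc(O[Si](C(C)C)(C(C)C)C(C)C)c2)c1 | intermediate
23 | 5-[(E)-14-(3-hydroxy-5-methoxyphenyl)tetradec-6-enyl]benzene-1,3-diol | COc1cc(O)cc(CCCCCCC/C=C/CCCCCc2cc(O)cc(O)c2)c1 | target

## Step count and least certain steps

Total step count: 9. Longest linear sequence: 7 steps (steps 1, 2, 4, 5, 6, 8 and 9, from non-8-yn-1-ol); steps 3 and 7 are single-step side branches.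

**Step 8 (key step).** The volatile alkyne may escape from solution or polymerise thermally before the vinylketene is trapped. The ketene would then dimerise or acylate the product phenol, and the cascade would stall. Fallback: give up ring construction and attach a ready-made ring A, setting out from bromide 10. Purchased 3-bromo-5-methoxyphenol F1 would be silylated (TIPSCl, imidazole, DMF) to (3-bromo-5-methoxyphenoxy)triisopropylsilane F2. Grignard reagent 12, made from 10 as in step 6, would be coupled with F2 in THF under Pd(dppf)Cl2 catalysis (Kumada–Corriu coupling) to give 1-[(E)-14-[3,5-bis(triisopropylsilyloxy)phenyl]tetradec-8-enyl]-3-methoxy-5-(triisopropylsilyloxy)benzene F3. Buffered TBAF would then remove all three silyl groups, and the fallback rejoins the route at 23.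

**Step 6.** Three processes are most likely to cost material:
- Wurtz-type homocoupling during magnesium insertion into a high-molecular-weight bromide.
- Proton abstraction from C4 of 11 in place of carbonyl addition.
- Acid-promoted hydration or cleavage of the strained enone during the hydrolysis.

Fallback: build the four-membered ring by cycloaddition instead of adding a carbanion to it, setting out from 10. LiC≡CH·H2NCH2CH2NH2 in DMSO would give the terminal alkyne 1-[(E)-hexadec-6-en-15-ynyl]-3,5-bis(triisopropylsilyloxy)benzene F4. Trichloroacetyl chloride and Zn(Cu) in Et2O/DME (dichloroketene generated in the flask, kept near one equivalent) should add to the triple bond in preference to the trans-dialkyl olefin, a slow ketenophile. This would give 4,4-dichloro-3-[(E)-14-[3,5-bis(triisopropylsilyloxy)phenyl]tetradec-8-enyl]cyclobut-2-en-1-one F5. Zn, AcOH and TMEDA in ethanol would remove both chlorines and return the route to 14.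

**Step 4.** Three processes are most likely to go wrong:
- Slow hydroboration of the internal E olefin by the excess borane that the free hydroxyl requires.
- β-Hydride elimination from the alkylpalladium intermediate, leading to reduced arene.
- Partial loss of the aryl silyl ethers to aqueous base at 60 °C.

Fallback: form the aryl–alkyl bond by copper-catalysed Grignard coupling before the chain is assembled, setting out from 7 and 1. Magnesium insertion into 7 and Li2CuCl4-catalysed coupling with excess 1,5-dibromopentane F6 would give 1-(5-bromopentyl)-3,5-bis(triisopropylsilyloxy)benzene F7. Dianion 3, made from 1 as in step 1, would be alkylated with F7 to give 14-[3,5-bis(triisopropylsilyloxy)phenyl]tetradec-8-yn-1-ol F8. Sodium in liquid ammonia without added alcohol, so that ring B is not reduced, would give the E olefin and rejoin the route at 9.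

**Step 7.** The low-boiling alkyne may be lost during isolation or polymerise on standing, and the ammonia-free sodium alkynide residue is pyrophoric. Fallback: separate the two eliminations so that no metal alkynide is formed, setting out from 15. TMSOTf and i-Pr2NEt in CH2Cl2 would remove one methanol unit to give 1-chloro-2-methoxyethene F9, a distillable liquid. Passing F9 over hot powdered KOH would eliminate hydrogen chloride and distil the product straight into cold toluene, rejoining the route at 17.

## Further compounds

F1 | step 8 | 3-bromo-5-methoxyphenol | COc1cc(O)cc(Br)c1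
F2 | step 8 | (3-bromo-5-methoxyphenoxy)triisopropylsilane | COc1cc(Br)cc(O[Si](C(C)C)(C(C)C)C(C)C)c1
F3 | step 8 | 1-[(E)-14-[3,5-bis(triisopropylsilyloxy)phenyl]tetradec-8-enyl]-3-methoxy-5-(triisopropylsilyloxy)benzene | COc1cc(O[Si](C(C)C)(C(C)C)C(C)C)cc(CCCCCCC/C=C/CCCCCc2cc(O[Si](C(C)C)(C(C)C)C(C)C)cc(O[Si](C(C)C)(C(C)C)C(C)C)c2)c1
F4 | step 6 | 1-[(E)-hexadec-6-en-15-ynyl]-3,5-bis(triisopropylsilyloxy)benzene | C#CCCCCCCC/C=C/CCCCCc1cc(O[Si](C(C)C)(C(C)C)C(C)C)cc(O[Si](C(C)C)(C(C)C)C(C)C)c1
F5 | step 6 | 4,4-dichloro-3-[(E)-14-[3,5-bis(triisopropylsilyloxy)phenyl]tetradec-8-enyl]cyclobut-2-en-1-one | O=C1C=C(CCCCCCC/C=C/CCCCCc2cc(O[Si](C(C)C)(C(C)C)C(C)C)cc(O[Si](C(C)C)(C(C)C)C(C)C)c2)C1(Cl)Cl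
F6 | step 4 | 1,5-dibromopentane | BrCCCCCBr
F7 | step 4 | 1-(5-bromopentyl)-3,5-bis(triisopropylsilyloxy)benzene | BrCCCCCc1cc(O[Si](C(C)C)(C(C)C)C(C)C)cc(O[Si](C(C)C)(C(C)C)C(C)C)c1
F8 | step 4 | 14-[3,5-bis(triisopropylsilyloxy)phenyl]tetradec-8-yn-1-ol | OCCCCCCCC#CCCCCCc1cc(O[Si](C(C)C)(C(C)C)C(C)C)cc(O[Si](C(C)C)(C(C)C)C(C)C)c1
F9 | step 7 | 1-chloro-2-methoxyethene (E/Z mixture) | COC=CCl
A1 | alternative 1 | 1-[14-[3,5-bis(methoxymethoxy)phenyl]tetradec-8-ynyl]-3-methoxy-5-(methoxymethoxy)benzene | COCOc1cc(OC)cc(CCCCCCCC#CCCCCCc2cc(OCOC)cc(OCOC)c2)c1
A2 | alternative 1 | 1-(7-bromoheptyl)-3-methoxy-5-(methoxymethoxy)benzene | COCOc1cc(OC)cc(CCCCCCCBr)c1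
A3 | alternative 1 | 1-(5-bromopentyl)-3,5-bis(methoxymethoxy)benzene | COCOc1cc(OCOC)cc(CCCCCBr)c1
A4 | alternative 1 | ethyne | C#C
A5 | alternative 2 | 5-[(E)-14-[3,5-bis(methoxymethoxy)phenyl]tetradec-8-enyl]-7-hydroxy-2,2-dimethyl-1,3-benzodioxin-4-one | CC1(C)OC(=O)c2c(CCCCCCC/C=C/CCCCCc3cc(OCOC)cc(OCOC)c3)cc(O)cc2O1
A6 | alternative 2 | 6-[(E)-18-[3,5-bis(methoxymethoxy)phenyl]-2,4-dioxooctadec-12-enyl]-2,2-dimethyl-1,3-dioxin-4-one | CC1(C)OC(=O)C=C(CC(=O)CC(=O)CCCCCCC/C=C/CCCCCc2cc(OCOC)cc(OCOC)c2)O1
A7 | alternative 3 | 5-[(E)-14-(3-hydroxy-5-methoxyphenyl)tetradec-6-enyl]cyclohexane-1,3-dione | O=C1CC(=O)CC(CCCCC/C=C/CCCCCCCc2cc(OC)cc(O)c2)C1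
A8 | alternative 3 | (3E,10E)-18-(3-hydroxy-5-methoxyphenyl)octadeca-3,10-dien-2-one | CC(=O)/C=C/CCCCC/C=C/CCCCCCCc1cc(OC)cc(O)c1
A9 | alternative 3 | dimethyl propanedioate | COC(=O)CC(=O)OC
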